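**Plan** (side chain numbered C1, the CH2 on the quinone, to C36)

1. Retrosynthesis: first unmask the quinone from a 1,4-dimethoxynaphthalene; then cut C15–C16, which splits the molecule into the C26 homoallylic boronic ester 21 (fragment 1) and the C30 (Z)-alkenyl iodide 35 (fragment 2); then cut C1–C2 and each CH2–C≡C bond made from a propyne unit.
2. The feature that allows the union: C15 is the methyl-bearing sp2 carbon of the C14=C15 trisubstituted alkene and can carry lithium, then boron; C16 is a primary sp3 carbon that can migrate from boron to C15. No ring is formed; the naphthalene ring system is brought in intact.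
3. Forward: (R)-citronellyl bromide gives alkyne 3 and allylic alcohol 6, which serve both halves. Each further E-isoprene unit comes from one repeating cycle: bromide, propargylation, Cp2ZrCl2-catalysed methylalumination with an electrophile.
4. Fragment 1 is 6 plus two more cycles. Fragment 2 is 6 after hydrogenation, one more propyne, ozonolysis, methylalumination with nickel coupling to the naphthalene, and iodo-olefination.
5. Union by a Zweifel-type boronate rearrangement makes C15–C16 and the 14E alkene together; (NH4)2Ce(NO3)6 then releases the quinone.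
6. Stereochemistry: C11 and C31 both come from (R)-citronellyl bromide; C7 from Ru(OAc)2[(S)-BINAP] hydrogenation of 6; 2E, 18E, 22E, 26E from syn methylalumination; 14E from the Z-iodide by stereospecific inversion.

Key step: step 20

**Route**

Step 1
Reactants: 1 (R)-citronellyl bromide
Product: 3 (6S)-6,10-dimethylundec-9-en-1-yne, via silylalkyne 2 (not isolated)
Conditions: 1-(trimethylsilyl)propyne, n-BuLi, THF, −78 °C; add 1, DMPU, −78 °C → rt; then MeOH, K2CO3, rt
Reagents that add atoms: 1-(trimethylsilyl)propyne CC#C[Si](C)(C)C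
Why: SN2 propargylation of the primary bromide by the lithiated silylpropyne followed by methanolysis of the C–Si bond should give the terminal alkyne; the stereocentre is untouched (the descriptor changes from R to S only through CIP priorities).

Step 2
Reactants: 3 (6S)-6,10-dimethylundec-9-en-1-yne
Product: 6 (2E,7S)-3,7,11-trimethyldodeca-2,10-dien-1-ol, via alkenylalane 4 (not isolated), via lithium alanate 5 (not isolated)
Conditions: Me3Al, Cp2ZrCl2 (20 mol%), (CH2Cl)2, rt; then n-BuLi, THF/hexane, −78 → 0 °C; (CH2O)n, rt; dilute HCl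
Reagents that add atoms: trimethylaluminium C[Al](C)C; formaldehyde (as paraformaldehyde) C=O
Why: Negishi zirconium-catalysed methylalumination adds CH3 and Al syn across the terminal alkyne with Al at the terminus, and the alanate adds to formaldehyde with retention, so the allylic alcohol should form as the 2E isomer while the remote trisubstituted alkene is inert.

Step 3
Reactants: 6 (2E,7S)-3,7,11-trimethyldodeca-2,10-dien-1-ol
Product: 7 (2E,7S)-1-bromo-3,7,11-trimethyldodeca-2,10-diene
Conditions: CBr4, PPh3, CH2Cl2, −20 → 0 °C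
Reagents that add atoms: carbon tetrabromide BrC(Br)(Br)Br
Why: Appel bromination of a primary allylic alcohol proceeds by SN2 displacement of the oxyphosphonium group and should keep the alkene position and E geometry.

Step 4
Reactants: 7 (2E,7S)-1-bromo-3,7,11-trimethyldodeca-2,10-diene
Product: 9 (5E,10S)-6,10,14-trimethylpentadeca-5,13-dien-1-yne, via silylalkyne 8 (not isolated)
Conditions: 1-(trimethylsilyl)propyne, n-BuLi, THF, −78 °C; add 7, −78 → 0 °C; then MeOH, K2CO3, rt
Reagents that add atoms: 1-(trimethylsilyl)propyne CC#C[Si](C)(C)C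
Why: The same propargylation as in step 1, here by direct SN2 attack at the primary allylic carbon, which should leave the 5E alkene unchanged.

Step 5
Reactants: 9 (5E,10S)-6,10,14-trimethylpentadeca-5,13-dien-1-yne
Product: 12 (2E,6E,11S)-3,7,11,15-tetramethylhexadeca-2,6,14-trien-1-ol, via alkenylalane 10 (not isolated), via lithium alanate 11 (not isolated)
Conditions: Me3Al, Cp2ZrCl2 (20 mol%), (CH2Cl)2, rt; then n-BuLi, THF/hexane, −78 → 0 °C; (CH2O)n, rt; dilute HCl
Reagents that add atoms: trimethylaluminium C[Al](C)C; formaldehyde (as paraformaldehyde) C=O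
Why: Second turn of the Negishi methylalumination/formaldehyde sequence, in which syn addition again fixes the new 2E alkene.

Step 6
Reactants: 12 (2E,6E,11S)-3,7,11,15-tetramethylhexadeca-2,6,14-trien-1-ol
Product: 13 (2E,6E,11S)-1-bromo-3,7,11,15-tetramethylhexadeca-2,6,14-triene
Conditions: CBr4, PPh3, CH2Cl2, −20 → 0 °C
Reagents that add atoms: carbon tetrabromide BrC(Br)(Br)Br
Why: Appel bromination as in step 3.

Step 7
Reactants: 13 (2E,6E,11S)-1-bromo-3,7,11,15-tetramethylhexadeca-2,6,14-triene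
Product: 15 (5E,9E,14S)-6,10,14,18-tetramethylnonadeca-5,9,17-trien-1-yne, via silylalkyne 14 (not isolated)
Conditions: 1-(trimethylsilyl)propyne, n-BuLi, THF, −78 °C; add 13, −78 → 0 °C; then MeOH, K2CO3, rt
Reagents that add atoms: 1-(trimethylsilyl)propyne CC#C[Si](C)(C)C
Why: Propargylation and desilylation as in step 4.

Step 8
Reactants: 15 (5E,9E,14S)-6,10,14,18-tetramethylnonadeca-5,9,17-trien-1-yne
Product: 18 (3E,7E,11E,16S)-4,8,12,16,20-pentamethylhenicosa-3,7,11,19-tetraen-1-ol, via alkenylalane 16 (not isolated), via lithium alanate 17 (not isolated)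
Conditions: Me3Al, Cp2ZrCl2 (20 mol%), (CH2Cl)2, rt; then n-BuLi, THF/hexane, −78 → 0 °C; oxirane, −78 °C → rt; dilute HCl
Reagents that add atoms: trimethylaluminium C[Al](C)C; oxirane C1CO1
Why: Negishi methylalumination followed by ring opening of oxirane by the alkenylalanate (retention at the alkenyl carbon) should give the E-homoallylic alcohol that already carries C16 and C17.

Step 9
Reactants: 18 (3E,7E,11E,16S)-4,8,12,16,20-pentamethylhenicosa-3,7,11,19-tetraen-1-ol
Product: 19 (3E,7E,11E,16S)-1-iodo-4,8,12,16,20-pentamethylhenicosa-3,7,11,19-tetraene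
Conditions: I2, PPh3, imidazole, CH2Cl2, 0 °C → rt
Reagents that add atoms: iodine II
Why: Appel-type iodination of a primary alcohol by SN2 displacement, which does not touch the alkenes.

Step 10
Reactants: 19 (3E,7E,11E,16S)-1-iodo-4,8,12,16,20-pentamethylhenicosa-3,7,11,19-tetraene
Product: 21 4,4,5,5-tetramethyl-2-[(3E,7E,11E,16S)-4,8,12,16,20-pentamethylhenicosa-3,7,11,19-tetraen-1-yl]-1,3,2-dioxaborolane, via alkyllithium 20 (not isolated)
Conditions: t-BuLi (2.1 equiv), Et2O/pentane, −78 °C; then 2-isopropoxy-4,4,5,5-tetramethyl-1,3,2-dioxaborolane, −78 °C → rt; aq. NH4Cl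
Reagents that add atoms: 2-isopropoxy-4,4,5,5-tetramethyl-1,3,2-dioxaborolane CC(C)OB1OC(C)(C)C(C)(C)O1
Why: Lithium–iodine exchange gives a homoallyllithium that is borylated by the alkoxyboronate (polar borylation of an organolithium), a path that avoids radical intermediates which could scramble the neighbouring alkene.

Step 11
Reactants: 6 (2E,7S)-3,7,11-trimethyldodeca-2,10-dien-1-ol
Product: 22 (3R,7S)-3,7,11-trimethyldodec-10-en-1-ol
Conditions: H2 (100 atm), Ru(OAc)2[(S)-BINAP] (0.5 mol%), MeOH/H2O 95:5, 20 °C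
Reagents that add atoms: none
Why: Noyori asymmetric hydrogenation of a geraniol-type allylic alcohol, in which the hydroxyl binds ruthenium and the (S)-BINAP ligand should set C3 as R (the sense in which geraniol gives (R)-citronellol), while the unfunctionalised trisubstituted alkene is not reduced.

Step 12
Reactants: 22 (3R,7S)-3,7,11-trimethyldodec-10-en-1-ol
Product: 23 (6S,10R)-12-bromo-2,6,10-trimethyldodec-2-ene
Conditions: CBr4, PPh3, CH2Cl2, 0 °C
Reagents that add atoms: carbon tetrabromide BrC(Br)(Br)Br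
Why: Appel bromination of a primary alcohol by SN2 displacement remote from both stereocentres.

Step 13
Reactants: 23 (6S,10R)-12-bromo-2,6,10-trimethyldodec-2-ene
Product: 25 (6R,10S)-6,10,14-trimethylpentadec-13-en-1-yne, via silylalkyne 24 (not isolated)
Conditions: 1-(trimethylsilyl)propyne, n-BuLi, THF, −78 °C; add 23, DMPU, −78 °C → rt; then MeOH, K2CO3, rt
Reagents that add atoms: 1-(trimethylsilyl)propyne CC#C[Si](C)(C)C
Why: Propargylation and desilylation as in step 1, which brings in C2–C4 of the side chain.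

Step 14
Reactants: 25 (6R,10S)-6,10,14-trimethylpentadec-13-en-1-yne
Product: 27 (4S,8R)-4,8-dimethyltridec-12-yn-1-ol, via alkynal 26 (not isolated)
Conditions: O3, CH2Cl2/MeOH, Sudan Red 7B end point, −78 °C; then NaBH4, −78 °C → rt
Reagents that add atoms: ozone [O-][O+]=O
Why: Ozonolysis with reductive work-up cleaves the electron-rich trisubstituted alkene much faster than the terminal alkyne (the dye marks the end point), and the aldehyde has only a CH2 at its α-position, so no stereocentre can epimerise.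

Step 15
Reactants: 28 menadione
Product: 30 1,4-dimethoxy-2-methylnaphthalene, via menadiol 29 (not isolated)
Conditions: Na2S2O4, H2O/EtOAc, rt; then Me2SO4, KOH, acetone, reflux
Reagents that add atoms: dimethyl sulfate COS(=O)(=O)OC
Why: Dithionite reduction of the quinone followed by Williamson O-methylation of the hydroquinone masks the quinone as its dimethyl ether, which tolerates the organometallic steps.

Step 16
Reactants: 30 1,4-dimethoxy-2-methylnaphthalene
Product: 31 2-(chloromethyl)-1,4-dimethoxy-3-methylnaphthalene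
Conditions: (CH2O)n, conc. HCl, AcOH, 40 °C
Reagents that add atoms: formaldehyde (as paraformaldehyde) C=O; hydrogen chloride Cl
Why: Blanc chloromethylation should occur at C3, the only free position of the electron-rich dimethoxy ring.

Step 17
Reactants: 27 (4S,8R)-4,8-dimethyltridec-12-yn-1-ol; 31 2-(chloromethyl)-1,4-dimethoxy-3-methylnaphthalene
Product: 33 (4S,8R,12E)-14-(1,4-dimethoxy-3-methylnaphthalen-2-yl)-4,8,12-trimethyltetradec-12-en-1-ol, via alkenylalane 32 (not isolated)
Conditions: Me3Al (3.5 equiv), Cp2ZrCl2 (25 mol%), (CH2Cl)2, 0 °C → rt; excess Me3Al removed in vacuo; then 31, NiCl2(PPh3)2 (5 mol%) pre-reduced with n-BuLi (10 mol%) to zerovalent nickel, THF, 0 °C → rt; dilute HCl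
Reagents that add atoms: trimethylaluminium C[Al](C)C
Why: Negishi methylalumination (the hydroxyl carried as its dimethylaluminium alkoxide) followed by nickel-catalysed cross-coupling of the alkenylalane with the benzylic chloride, which proceeds with retention, should form C1–C2 and set the 2E alkene of the side chain.

Step 18
Reactants: 33 (4S,8R,12E)-14-(1,4-dimethoxy-3-methylnaphthalen-2-yl)-4,8,12-trimethyltetradec-12-en-1-ol
Product: 34 (4S,8R,12E)-14-(1,4-dimethoxy-3-methylnaphthalen-2-yl)-4,8,12-trimethyltetradec-12-enal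
Conditions: Dess–Martin periodinane, NaHCO3, CH2Cl2, 0 °C → rt
Reagents that add atoms: none
Why: Dess–Martin oxidation of a primary alcohol under buffered conditions, which leaves the alkene and the electron-rich arene alone.

Step 19
Reactants: 34 (4S,8R,12E)-14-(1,4-dimethoxy-3-methylnaphthalen-2-yl)-4,8,12-trimethyltetradec-12-enal
Product: 35 2-[(2E,7R,11S,14Z)-15-iodo-3,7,11-trimethylhexadeca-2,14-dien-1-yl]-1,4-dimethoxy-3-methylnaphthalene
Conditions: EtPPh3I, n-BuLi, THF, rt; I2, −78 °C; NaN(SiMe3)2, −20 °C; add 34, −78 → −20 °C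
Reagents that add atoms: ethyltriphenylphosphonium iodide CC[P+](c1ccccc1)(c1ccccc1)c1ccccc1.[I-]; iodine II
Why: Wittig olefination with the α-iodoethylidene ylide (Stork–Zhao-type iodo-olefination) should place iodine cis to the chain under kinetic control and so give the Z-iodoalkene that the union requires.

Step 20
Reactants: 35 2-[(2E,7R,11S,14Z)-15-iodo-3,7,11-trimethylhexadeca-2,14-dien-1-yl]-1,4-dimethoxy-3-methylnaphthalene; 21 4,4,5,5-tetramethyl-2-[(3E,7E,11E,16S)-4,8,12,16,20-pentamethylhenicosa-3,7,11,19-tetraen-1-yl]-1,3,2-dioxaborolane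
Product: 39 2-[(2E,7R,11S,14E,18E,22E,26E,31S)-3,7,11,15,19,23,27,31,35-nonamethylhexatriaconta-2,14,18,22,26,34-hexaen-1-yl]-1,4-dimethoxy-3-methylnaphthalene, via alkenyllithium 36 (not isolated), via lithium boronate 37 (not isolated), via iodoboronic ester 38 (not isolated)
Conditions: 35, t-BuLi (2.0 equiv), THF/Et2O, −78 °C; add 21 (1.1 equiv), −78 °C; I2 (1.1 equiv), THF, −78 °C; NaOMe, MeOH, −78 °C → rt; aq. Na2S2O3
Reagents that add atoms: none
Why: Iodine–lithium exchange on 35 with retention gives alkenyllithium 36, which adds to the trigonal boron of 21 to give boronate 37; iodine then forms an iodonium ion on the alkenyl–boron π bond, the primary carbon C16 migrates from boron to C15 anti to the breaking C15–I bond (this makes C15–C16 and gives 38), and methoxide attack on boron triggers anti elimination of boron and iodine. The closest known reaction type is the Zweifel olefination of alkenyllithium–boronic ester ate complexes, which is stereospecific with net inversion of the alkenyl geometry. No ring is closed. No permanent stereocentre is created (the two in 38 are erased); the 14E geometry is controlled by the Z geometry of 35 through the anti-migration/anti-elimination sequence, which leaves the migrated chain trans to C13. The step needs iodine to attack only the boronate alkene in the presence of five other trisubstituted alkenes and the dimethoxynaphthalene, which the anionic and far more nucleophilic ate complex, one equivalent of iodine and −78 °C should secure; C16 is the only carbon ligand on boron besides the alkenyl group, so no other group can migrate.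

Step 21
Reactants: 39 2-[(2E,7R,11S,14E,18E,22E,26E,31S)-3,7,11,15,19,23,27,31,35-nonamethylhexatriaconta-2,14,18,22,26,34-hexaen-1-yl]-1,4-dimethoxy-3-methylnaphthalene
Product: 40 2-methyl-3-[(2E,7R,11S,14E,18E,22E,26E,31S)-3,7,11,15,19,23,27,31,35-nonamethylhexatriaconta-2,14,18,22,26,34-hexaen-1-yl]naphthalene-1,4-dione
Conditions: (NH4)2Ce(NO3)6 (2.5 equiv), MeCN/H2O/CH2Cl2, 0 °C
Reagents that add atoms: water O
Why: Oxidative demethylation of a hydroquinone dimethyl ether by tetravalent cerium (aryl–oxygen cleavage, the quinone oxygens coming from water) is standard for polyprenyl quinones and should be fast enough at 0 °C to spare the isolated alkenes.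

**Compound list**

1 | (R)-citronellyl bromide, (6R)-8-bromo-2,6-dimethyloct-2-ene | CC(C)=CCC[C@@H](C)CCBr | starting material
2 | trimethyl[(6S)-6,10-dimethylundec-9-en-1-yn-1-yl]silane | CC(C)=CCC[C@@H](C)CCCC#C[Si](C)(C)C | intermediate
3 | (6S)-6,10-dimethylundec-9-en-1-yne | CC(C)=CCC[C@@H](C)CCCC#C | intermediate
4 | dimethyl[(1E,6S)-2,6,10-trimethylundeca-1,9-dien-1-yl]alane | CC(C)=CCC[C@@H](C)CCC/C(C)=C/[Al](C)C | intermediate
5 | lithium butyl(dimethyl)[(1E,6S)-2,6,10-trimethylundeca-1,9-dien-1-yl]alanate | [Li+].CC(C)=CCC[C@@H](C)CCC/C(C)=C/[Al-](C)(C)CCCC | intermediate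
6 | (2E,7S)-3,7,11-trimethyldodeca-2,10-dien-1-ol | CC(C)=CCC[C@@H](C)CCC/C(C)=C/CO | intermediate
7 | (2E,7S)-1-bromo-3,7,11-trimethyldodeca-2,10-diene | CC(C)=CCC[C@@H](C)CCC/C(C)=C/CBr | intermediate
8 | trimethyl[(5E,10S)-6,10,14-trimethylpentadeca-5,13-dien-1-yn-1-yl]silane | CC(C)=CCC[C@@H](C)CCC/C(C)=C/CCC#C[Si](C)(C)C | intermediate
9 | (5E,10S)-6,10,14-trimethylpentadeca-5,13-dien-1-yne | CC(C)=CCC[C@@H](C)CCC/C(C)=C/CCC#C | intermediate
10 | dimethyl[(1E,5E,10S)-2,6,10,14-tetramethylpentadeca-1,5,13-trien-1-yl]alane | CC(C)=CCC[C@@H](C)CCC/C(C)=C/CC/C(C)=C/[Al](C)C | intermediate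
11 | lithium butyl(dimethyl)[(1E,5E,10S)-2,6,10,14-tetramethylpentadeca-1,5,13-trien-1-yl]alanate | [Li+].CC(C)=CCC[C@@H](C)CCC/C(C)=C/CC/C(C)=C/[Al-](C)(C)CCCC | intermediate
12 | (2E,6E,11S)-3,7,11,15-tetramethylhexadeca-2,6,14-trien-1-ol | CC(C)=CCC[C@@H](C)CCC/C(C)=C/CC/C(C)=C/CO | intermediate
13 | (2E,6E,11S)-1-bromo-3,7,11,15-tetramethylhexadeca-2,6,14-triene | CC(C)=CCC[C@@H](C)CCC/C(C)=C/CC/C(C)=C/CBr | intermediate
14 | trimethyl[(5E,9E,14S)-6,10,14,18-tetramethylnonadeca-5,9,17-trien-1-yn-1-yl]silane | CC(C)=CCC[C@@H](C)CCC/C(C)=C/CC/C(C)=C/CCC#C[Si](C)(C)C | intermediate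
15 | (5E,9E,14S)-6,10,14,18-tetramethylnonadeca-5,9,17-trien-1-yne | CC(C)=CCC[C@@H](C)CCC/C(C)=C/CC/C(C)=C/CCC#C | intermediate
16 | dimethyl[(1E,5E,9E,14S)-2,6,10,14,18-pentamethylnonadeca-1,5,9,17-tetraen-1-yl]alane | CC(C)=CCC[C@@H](C)CCC/C(C)=C/CC/C(C)=C/CC/C(C)=C/[Al](C)C | intermediate
17 | lithium butyl(dimethyl)[(1E,5E,9E,14S)-2,6,10,14,18-pentamethylnonadeca-1,5,9,17-tetraen-1-yl]alanate | [Li+].CC(C)=CCC[C@@H](C)CCC/C(C)=C/CC/C(C)=C/CC/C(C)=C/[Al-](C)(C)CCCC | intermediate
18 | (3E,7E,11E,16S)-4,8,12,16,20-pentamethylhenicosa-3,7,11,19-tetraen-1-ol | CC(C)=CCC[C@@H](C)CCC/C(C)=C/CC/C(C)=C/CC/C(C)=C/CCO | intermediate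
19 | (3E,7E,11E,16S)-1-iodo-4,8,12,16,20-pentamethylhenicosa-3,7,11,19-tetraene | CC(C)=CCC[C@@H](C)CCC/C(C)=C/CC/C(C)=C/CC/C(C)=C/CCI | intermediate
20 | [(3E,7E,11E,16S)-4,8,12,16,20-pentamethylhenicosa-3,7,11,19-tetraen-1-yl]lithium | CC(C)=CCC[C@@H](C)CCC/C(C)=C/CC/C(C)=C/CC/C(C)=C/CC[Li] | intermediate
21 | 4,4,5,5-tetramethyl-2-[(3E,7E,11E,16S)-4,8,12,16,20-pentamethylhenicosa-3,7,11,19-tetraen-1-yl]-1,3,2-dioxaborolane (fragment 1) | CC(C)=CCC[C@@H](C)CCC/C(C)=C/CC/C(C)=C/CC/C(C)=C/CCB1OC(C)(C)C(C)(C)O1 | intermediate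
22 | (3R,7S)-3,7,11-trimethyldodec-10-en-1-ol | CC(C)=CCC[C@@H](C)CCC[C@@H](C)CCO | intermediate
23 | (6S,10R)-12-bromo-2,6,10-trimethyldodec-2-ene | CC(C)=CCC[C@@H](C)CCC[C@@H](C)CCBr | intermediate
24 | trimethyl[(6R,10S)-6,10,14-trimethylpentadec-13-en-1-yn-1-yl]silane | CC(C)=CCC[C@@H](C)CCC[C@@H](C)CCCC#C[Si](C)(C)C | intermediate
25 | (6R,10S)-6,10,14-trimethylpentadec-13-en-1-yne | CC(C)=CCC[C@@H](C)CCC[C@@H](C)CCCC#C | intermediate
26 | (4S,8R)-4,8-dimethyltridec-12-ynal | O=CCC[C@@H](C)CCC[C@@H](C)CCCC#C | intermediate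
27 | (4S,8R)-4,8-dimethyltridec-12-yn-1-ol | OCCC[C@@H](C)CCC[C@@H](C)CCCC#C | intermediate
28 | menadione, 2-methylnaphthalene-1,4-dione | CC1=CC(=O)c2ccccc2C1=O | starting material
29 | menadiol, 2-methylnaphthalene-1,4-diol | Cc1cc(O)c2ccccc2c1O | intermediate
30 | 1,4-dimethoxy-2-methylnaphthalene | COc1cc(C)c(OC)c2ccccc12 | intermediate
31 | 2-(chloromethyl)-1,4-dimethoxy-3-methylnaphthalene | COc1c(C)c(CCl)c(OC)c2ccccc12 | intermediate
32 | dimethylaluminium (4S,8R,12E)-13-(dimethylalumanyl)-4,8,12-trimethyltridec-12-en-1-olate | C[Al](C)OCCC[C@@H](C)CCC[C@@H](C)CCC/C(C)=C/[Al](C)C | intermediate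
33 | (4S,8R,12E)-14-(1,4-dimethoxy-3-methylnaphthalen-2-yl)-4,8,12-trimethyltetradec-12-en-1-ol | OCCC[C@@H](C)CCC[C@@H](C)CCC/C(C)=C/Cc1c(C)c(OC)c2ccccc2c1OC | intermediate
34 | (4S,8R,12E)-14-(1,4-dimethoxy-3-methylnaphthalen-2-yl)-4,8,12-trimethyltetradec-12-enal | O=CCC[C@@H](C)CCC[C@@H](C)CCC/C(C)=C/Cc1c(C)c(OC)c2ccccc2c1OC | intermediate
35 | 2-[(2E,7R,11S,14Z)-15-iodo-3,7,11-trimethylhexadeca-2,14-dien-1-yl]-1,4-dimethoxy-3-methylnaphthalene (fragment 2) | C/C(I)=C/CC[C@@H](C)CCC[C@@H](C)CCC/C(C)=C/Cc1c(C)c(OC)c2ccccc2c1OC | intermediate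
36 | alkenyllithium from 35, lithium on C15 cis to C13 | C/C([Li])=C/CC[C@@H](C)CCC[C@@H](C)CCC/C(C)=C/Cc1c(C)c(OC)c2ccccc2c1OC | intermediate
37 | lithium boronate: boron of 21 bearing C16 and C15, boron cis to C13 | [Li+].CC(C)=CCC[C@@H](C)CCC/C(C)=C/CC/C(C)=C/CC/C(C)=C/CC[B-]1(OC(C)(C)C(C)(C)O1)/C(C)=C\CC[C@@H](C)CCC[C@@H](C)CCC/C(C)=C/Cc1c(C)c(OC)c2ccccc2c1OC | intermediate
38 | 14-iodo-15-(pinacolboryl) adduct of 39, anti arrangement from the migration; one of the two alkene-face diastereomers is drawn, the other has both new centres inverted and gives the same alkene | CC(C)=CCC[C@@H](C)CCC/C(C)=C/CC/C(C)=C/CC/C(C)=C/CC[C@](C)(B1OC(C)(C)C(C)(C)O1)[C@H](I)CC[C@@H](C)CCC[C@@H](C)CCC/C(C)=C/Cc1c(C)c(OC)c2ccccc2c1OC | intermediate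
39 | 2-[(2E,7R,11S,14E,18E,22E,26E,31S)-3,7,11,15,19,23,27,31,35-nonamethylhexatriaconta-2,14,18,22,26,34-hexaen-1-yl]-1,4-dimethoxy-3-methylnaphthalene | CC(C)=CCC[C@@H](C)CCC/C(C)=C/CC/C(C)=C/CC/C(C)=C/CC/C(C)=C/CC[C@@H](C)CCC[C@@H](C)CCC/C(C)=C/Cc1c(C)c(OC)c2ccccc2c1OC | intermediate
40 | 2-methyl-3-[(2E,7R,11S,14E,18E,22E,26E,31S)-3,7,11,15,19,23,27,31,35-nonamethylhexatriaconta-2,14,18,22,26,34-hexaen-1-yl]naphthalene-1,4-dione | CC(C)=CCC[C@@H](C)CCC/C(C)=C/CC/C(C)=C/CC/C(C)=C/CC/C(C)=C/CC[C@@H](C)CCC[C@@H](C)CCC/C(C)=C/CC1=C(C)C(=O)c2ccccc2C1=O | target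

**Totals**

Total step count: 21.
Longest linear sequence: 12 steps (steps 1–10, 20, 21, from (R)-citronellyl bromide).

**Steps most likely to fail, with fallbacks**

Step 20. Iodine may be consumed by the other alkenes or the arene, boronate formation may be incomplete, or the alkenyllithium may lose its geometry before capture. The fallback sets out from 35 and 19 and comes back at 39. It makes the same C15–C16 bond by a palladium-catalysed coupling that goes with retention, so it needs the E-iodide. 35 is dehydroiodinated with KOt-Bu (THF, 0 °C; anti elimination of the vinylic hydrogen and iodine) to the 2-alkyne 2-[(2E,7R,11S)-3,7,11-trimethylhexadec-2-en-14-yn-1-yl]-1,4-dimethoxy-3-methylnaphthalene F1. Schwartz hydrozirconation with excess Cp2Zr(H)Cl (THF, 40 °C, equilibration towards zirconium on the methyl-bearing carbon) should give the alkenylzirconocene chloride F2, and iodine then the (14E)-iodide 2-[(2E,7R,11S,14E)-15-iodo-3,7,11-trimethylhexadeca-2,14-dien-1-yl]-1,4-dimethoxy-3-methylnaphthalene F3. Iodide 19 is converted through alkyllithium 20 (t-BuLi, −78 °C) and ZnBr2 into the alkylzinc bromide bromo[(3E,7E,11E,16S)-4,8,12,16,20-pentamethylhenicosa-3,7,11,19-tetraen-1-yl]zinc F4. Negishi coupling of F3 with F4 (Pd(PPh3)4, zerovalent palladium, THF, rt) should then give 39.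

Step 19. The iodo-ylide may decompose before it adds, or the olefination may give poor Z/E control, which would pass directly into the 14E/14Z purity of the product. The fallback sets out from 34 and 19 and comes back at 39, replacing steps 19 and 20. Aldehyde 34 is converted with PPh3/CCl4 into the 1,1-dichloroalkene 2-[(2E,7R,11S)-15,15-dichloro-3,7,11-trimethylpentadeca-2,14-dien-1-yl]-1,4-dimethoxy-3-methylnaphthalene F5. Palladium-catalysed trans-selective monoalkylation (Negishi coupling, PdCl2(DPEphos), THF) with the alkylzinc bromide F4 replaces only the chloride trans to C13 and should give the (14Z)-15-chloro analogue of 39, F6. Methylation of the remaining chloride with retention (Me2Zn, Pd[P(t-Bu)3]2, THF) then gives 39.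

Step 17. The aluminium alkoxide may slow or poison the nickel catalyst, residual methylalane may transfer methyl to the benzylic chloride, or carbometalation may stall. The fallback sets out from 27 and 31 and comes back at 33, reversing the polarity of the C1–C2 coupling. 27 is silylated (t-BuMe2SiCl, imidazole, DMF) to tert-butyl{[(4S,8R)-4,8-dimethyltridec-12-yn-1-yl]oxy}dimethylsilane F7. Methylalumination (Me3Al, Cp2ZrCl2) gives the alkenylalane F8, and iodine the E-alkenyl iodide tert-butyl{[(4S,8R,12E)-13-iodo-4,8,12-trimethyltridec-12-en-1-yl]oxy}dimethylsilane F9. Chloride 31 with zinc dust and LiCl in THF gives the benzylic zinc chloride chloro[(1,4-dimethoxy-3-methylnaphthalen-2-yl)methyl]zinc F10. Negishi coupling of F9 with F10 (Pd(PPh3)4, zerovalent palladium, THF, rt) gives the silyl ether of 33, F11, and Bu4NF in THF then gives 33.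

Further compounds
F1 | step 20 | 2-[(2E,7R,11S)-3,7,11-trimethylhexadec-2-en-14-yn-1-yl]-1,4-dimethoxy-3-methylnaphthalene | CC#CCC[C@@H](C)CCC[C@@H](C)CCC/C(C)=C/Cc1c(C)c(OC)c2ccccc2c1OC
F2 | step 20 | alkenylzirconocene chloride from syn addition of Zr–H to F1, Cp2Zr(Cl) on C15 trans to C13 | C/C(=C\CC[C@@H](C)CCC[C@@H](C)CCC/C(C)=C/Cc1c(C)c(OC)c2ccccc2c1OC)[Zr](Cl)(C1C=CC=C1)C1C=CC=C1
F3 | step 20 | 2-[(2E,7R,11S,14E)-15-iodo-3,7,11-trimethylhexadeca-2,14-dien-1-yl]-1,4-dimethoxy-3-methylnaphthalene | C/C(I)=C\CC[C@@H](C)CCC[C@@H](C)CCC/C(C)=C/Cc1c(C)c(OC)c2ccccc2c1OC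
F4 | step 20 | bromo[(3E,7E,11E,16S)-4,8,12,16,20-pentamethylhenicosa-3,7,11,19-tetraen-1-yl]zinc | CC(C)=CCC[C@@H](C)CCC/C(C)=C/CC/C(C)=C/CC/C(C)=C/CC[Zn]Br
F5 | step 19 | 2-[(2E,7R,11S)-15,15-dichloro-3,7,11-trimethylpentadeca-2,14-dien-1-yl]-1,4-dimethoxy-3-methylnaphthalene | ClC(Cl)=CCC[C@@H](C)CCC[C@@H](C)CCC/C(C)=C/Cc1c(C)c(OC)c2ccccc2c1OC
F6 | step 19 | 2-[(2E,7R,11S,14Z,18E,22E,26E,31S)-15-chloro-3,7,11,19,23,27,31,35-octamethylhexatriaconta-2,14,18,22,26,34-hexaen-1-yl]-1,4-dimethoxy-3-methylnaphthalene | CC(C)=CCC[C@@H](C)CCC/C(C)=C/CC/C(C)=C/CC/C(C)=C/CC/C(Cl)=C/CC[C@@H](C)CCC[C@@H](C)CCC/C(C)=C/Cc1c(C)c(OC)c2ccccc2c1OC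
F7 | step 17 | tert-butyl{[(4S,8R)-4,8-dimethyltridec-12-yn-1-yl]oxy}dimethylsilane | CC(C)(C)[Si](C)(C)OCCC[C@@H](C)CCC[C@@H](C)CCCC#C
F8 | step 17 | {(1E,6R,10S)-13-[(tert-butyldimethylsilyl)oxy]-2,6,10-trimethyltridec-1-en-1-yl}dimethylalane | CC(C)(C)[Si](C)(C)OCCC[C@@H](C)CCC[C@@H](C)CCC/C(C)=C/[Al](C)C
F9 | step 17 | tert-butyl{[(4S,8R,12E)-13-iodo-4,8,12-trimethyltridec-12-en-1-yl]oxy}dimethylsilane | CC(C)(C)[Si](C)(C)OCCC[C@@H](C)CCC[C@@H](C)CCC/C(C)=C/I
F10 | step 17 | chloro[(1,4-dimethoxy-3-methylnaphthalen-2-yl)methyl]zinc | COc1c(C)c(C[Zn]Cl)c(OC)c2ccccc12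
F11 | step 17 | tert-butyl{[(4S,8R,12E)-14-(1,4-dimethoxy-3-methylnaphthalen-2-yl)-4,8,12-trimethyltetradec-12-en-1-yl]oxy}dimethylsilane | CC(C)(C)[Si](C)(C)OCCC[C@@H](C)CCC[C@@H](C)CCC/C(C)=C/Cc1c(C)c(OC)c2ccccc2c1OC
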